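(The earlier runs and the new flask are calculated for an exercise; noise was put on by code.)

What is left over in the oak run, neither starting material nor target, comes to 31.9% of the charge at 144 h, and that is consumed starting material which does not show as target. Oak is the flask asked about, read so far.

the same everywhere: starting material 0.50 M; initiator 25 mM; temperature 60 °C
- oak: partner 0.55 M; protic impurity 0.050 M; the very flask that is asked about, followed so far
- flask: partner 0.550 M; protic impurity 0.0500 M; time 8.0 d

- oak (time / h: target / %, starting material / %): 40.0: 30.8, 49.7; 72.0: 34.6, 37.6; 120: 40.6, 27.2; 144: 43.0, 25.1

(standard deviation of a reading: 0.5 percentage points)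

- Saturday's: at 8.0 d raise the temperature by 15 K, then wait 15 d
- Sunday's: at 8.0 d take out 90% of the released group then present, then wait 15 d
- Monday's: at 8.0 d add partner, 50.0% of the amount charged, then wait 15 d
- Tuesday's: change nothing and wait 15 d more

- what is added takes up no volume worth counting
- the numbers in the tables scatter by 0.5 percentage points (one standard deviation)
- the earlier runs do not show what temperature does; that part of a forecast is a guess

- target, in percent of the starting material first charged, at 8.0 d
- the remedy with the largest gain of target, or "none" below 2 percentage points (Saturday's / Sunday's / Monday's / Tuesday's / none)
- target present, in percent of the starting material first charged, after Sunday's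
- target present, in percent of the starting material first charged, after Monday's

Pooled over the last three oak readings, 56.3% of the consumed starting material stands as target. This is the split, target per starting material consumed, a selectivity read at 60 °C. The earliest oak reading gives 61.2%, so we leave it out of the mean.

Next we need the starting material at 8.0 d. Replacing its bending curve by a mean first-order constant from 72.0 h to 144 h gives 0.00561 /h, hence 19.2% left and 45.5% target. That constant is the weak link. Reforged on the last stretch of the oak run, it is 0.00335 /h, slower than the mean, which leaves 21.4% and gives 44.2% target. We commit to 44.9%. If the split holds, what remains is worth 11 percentage points more, whether we wait, remove released group or raise c(partner). Saturday's leaves the temperature of the readings, so this room does not bind it, and there we can only guess.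

The forecast says 47.5% (45.5% to 49.5%), above our 44.9%, picks Monday's, and gives 71% after Sunday's and 78% after Monday's, both above our split. Of Monday's it says: “Adding partner nearly doubles partner concentration and the rate”.

The flask gives 44.1%. The best remedy is Saturday's, gaining 15 points. Sunday's ends at 48.8% and Monday's at 52.8%, gains of 4.6 points and 8.7 points, each smaller than our room.

    target ⇌ isomer of the product (K = 0.710, k = 0.0610 /h, Ea = 119 kJ/mol, ΔH = −42.0 kJ/mol)
    crystals ⇌ released group, rate k2*(cs2 - [released group]) while solid is left; crystals form when [released group] > cs2 (solubility = 0.490 M, k = 2.60 /h)
    2 first chain carrier → ended chains (k = 5.70 × 10⁶ /M/s, Ea = 24.0 kJ/mol)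
    partner + protic impurity → quenched reagent (k = 0.0790 /M/h, Ea = 79.0 kJ/mol)
    starting material + initiating radical → capped initiator + first chain carrier (k = 6.60 × 10⁶ /M/h, Ea = 48.0 kJ/mol)
    partner + first chain carrier ⇌ target + second chain carrier (K = 0.330, k = 6.50 × 10⁵ /M/h, Ea = 38.0 kJ/mol, ΔH = −46.0 kJ/mol)
    starting material + second chain carrier → released group + first chain carrier (k = 3.70 × 10⁵ /M/h, Ea = 40.0 kJ/mol)
    initiator → 2 initiating radical (k = 0.00350 /h, Ea = 112 kJ/mol)
    (constants at 60 °C)

Target's forward step into isomer, taken alone, has a half-life of 11.4 h, far shorter than the 8.0 d the flask has stood. At 192 h the flask holds 44.1% target beside 31.0% isomer, a ratio of 0.703 close to the equilibrium constant 0.71, which is thermodynamic control. With 20% of starting material left, the split gives 45.0% here. A neighbouring flask charged with 0.85 M of starting material keeps 44% of it at 8.0 d, so the split gives 31.5%; computed, it holds 31.3%.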